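**Plan**

- Retrosynthesis: the three benzyl groups and the C5 methyl group of unit 1 are removed last. O1–C2 of unit 2 is then cut to a 2-hydroxyaryl ynone, and C4–C4a plus O1–C8a of unit 2 are cut together to a 3,5-bis(benzyloxy)benzyne and an arylpropiolic acid carrying unit 1.
- The acid is traced through its C(sp)–CO2H and aryl–C(sp) bonds to an aryl bromide. Unit 1 is cut at O1–C2 and C2–C3 to a deoxybenzoin and an aroyl chloride, and the deoxybenzoin to 3,5-dimethoxyphenol and an arylacetic acid.
- Forward order: ring C of unit 1 closes (step 3), the propiolic acid chain is attached (steps 4–5), ring A of unit 2 is joined by aryne insertion with no ring closure (step 8), ring C of unit 2 closes 6-endo (step 9), and deprotection follows.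
- Enabling feature: in ring A of unit 2 the ring oxygen on C8a and the acyl carbon C4 on C4a sit on adjacent carbons, with a further oxygen on C5 next to C4a. This is the pattern that C–O insertion of a 3-alkoxyaryne into a carboxylic acid delivers.
- Stereochemistry: the target has no stereocentre and no stereogenic double bond, so only regiochemistry has to be controlled.

Key step: step 8

Assumption: 4-(benzyloxy)benzoyl chloride, 3,5-bis(benzyloxy)phenol and ethynyltrimethylsilane are taken as purchased materials.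

**Route**

Step 1
Reactants: 1 3,5-dimethoxyphenol; 2 2-(5-bromo-2-methoxyphenyl)acetic acid
Product: 3 2-(5-bromo-2-methoxyphenyl)-1-(2-hydroxy-4,6-dimethoxyphenyl)ethan-1-one
Conditions: BF3·OEt2 (neat), 85 °C; aq NaOAc
Reagents that add atoms: none
Why: Friedel–Crafts acylation of the activated phenol by the arylacetic acid in BF3·OEt2, the standard deoxybenzoin synthesis, should place the acyl group ortho to the hydroxyl, where the ketone is held as a boron chelate, and should leave the aryl bromide untouched.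

Step 2
Reactants: 3 2-(5-bromo-2-methoxyphenyl)-1-(2-hydroxy-4,6-dimethoxyphenyl)ethan-1-one; 4 4-(benzyloxy)benzoyl chloride
Product: 5 2-[2-(5-bromo-2-methoxyphenyl)acetyl]-3,5-dimethoxyphenyl 4-(benzyloxy)benzoate
Conditions: Et3N, DMAP (cat.), CH2Cl2, 0 °C → rt
Reagents that add atoms: none
Why: DMAP-catalysed O-acylation of the phenol by the acid chloride is a routine esterification and sets up the Baker–Venkataraman rearrangement.

Step 3
Reactants: 5 2-[2-(5-bromo-2-methoxyphenyl)acetyl]-3,5-dimethoxyphenyl 4-(benzyloxy)benzoate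
Product: 7 2-[4-(benzyloxy)phenyl]-3-(5-bromo-2-methoxyphenyl)-5,7-dimethoxy-4H-chromen-4-one, via 1,3-diketone 6 (not isolated)
Conditions: t-BuOK (2.2 equiv), THF, 0 °C → rt; AcOH; then p-TsOH·H2O (cat.), PhMe, reflux
Reagents that add atoms: none
Why: The benzylic ketone enolate attacks the neighbouring aryl ester in a Baker–Venkataraman O-to-C acyl shift, and acid-catalysed cyclodehydration of the resulting 2-aryl-1,3-diketone should close the pyranone as in established routes to 2,3-diarylchromones.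

Step 4
Reactants: 7 2-[4-(benzyloxy)phenyl]-3-(5-bromo-2-methoxyphenyl)-5,7-dimethoxy-4H-chromen-4-one; 8 ethynyltrimethylsilane
Product: 9 2-[4-(benzyloxy)phenyl]-5,7-dimethoxy-3-{2-methoxy-5-[(trimethylsilyl)ethynyl]phenyl}-4H-chromen-4-one
Conditions: PdCl2(PPh3)2 (5 mol %), CuI (5 mol %), Et3N, DMF, 80 °C, sealed tube
Reagents that add atoms: none
Why: Sonogashira coupling of an aryl bromide with ethynyltrimethylsilane is routine and should tolerate the chromone and the benzyl ether.

Step 5
Reactants: 9 2-[4-(benzyloxy)phenyl]-5,7-dimethoxy-3-{2-methoxy-5-[(trimethylsilyl)ethynyl]phenyl}-4H-chromen-4-one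
Product: 10 3-(3-{2-[4-(benzyloxy)phenyl]-5,7-dimethoxy-4-oxo-4H-chromen-3-yl}-4-methoxyphenyl)prop-2-ynoic acid
Conditions: CsF (1.5 equiv), CO2 (1 atm), DMSO, rt; 1 M HCl, 0 °C
Reagents that add atoms: carbon dioxide, O=C=O
Why: Fluoride-triggered desilylative carboxylation of alkynylsilanes under CO2 in DMSO is a known route to propiolic acids at room temperature, which spares the chromone from strong base.

Step 6
Reactants: 11 3,5-bis(benzyloxy)phenol
Product: 12 3,5-bis(benzyloxy)-2-bromophenol
Conditions: NBS (1.0 equiv), CH2Cl2, −78 °C → rt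
Reagents that add atoms: N-bromosuccinimide, O=C1CCC(=O)N1Br
Why: Electrophilic aromatic bromination with NBS at low temperature in a non-polar solvent should go ortho to the hydroxyl at C2, the selectivity known for 3,5-dialkoxyphenols.

Step 7
Reactants: 12 3,5-bis(benzyloxy)-2-bromophenol
Product: 15 3,5-bis(benzyloxy)-2-(trimethylsilyl)phenyl trifluoromethanesulfonate, via aryl trimethylsilyl ether 13 (not isolated), via lithium 2-silylphenoxide 14 (not isolated)
Conditions: HMDS, THF, 65 °C, then evaporate; n-BuLi, THF, −100 °C; Tf2O, −100 °C → rt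
Reagents that add atoms: hexamethyldisilazane, C[Si](C)(C)N[Si](C)(C)C; trifluoromethanesulfonic anhydride, O=S(=O)(OS(=O)(=O)C(F)(F)F)C(F)(F)F
Why: O-silylation, bromine–lithium exchange and retro-Brook 1,3-migration of silicon from oxygen to carbon give the ortho-silyl phenoxide, which Tf2O traps as the triflate in the standard one-flask route to ortho-silylaryl triflates.

Step 8
Reactants: 10 3-(3-{2-[4-(benzyloxy)phenyl]-5,7-dimethoxy-4-oxo-4H-chromen-3-yl}-4-methoxyphenyl)prop-2-ynoic acid; 15 3,5-bis(benzyloxy)-2-(trimethylsilyl)phenyl trifluoromethanesulfonate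
Product: 18 1-[2,4-bis(benzyloxy)-6-hydroxyphenyl]-3-(3-{2-[4-(benzyloxy)phenyl]-5,7-dimethoxy-4-oxo-4H-chromen-3-yl}-4-methoxyphenyl)prop-2-yn-1-one, via cesium propiolate 16 (not isolated), via 3,5-bis(benzyloxy)benzyne 17 (not isolated)
Conditions: Cs2CO3 (0.5 equiv), MeOH, rt, evaporate, dry (PhMe azeotrope); then 15 (1.5 equiv, slow addition), CsF (3 equiv), THF, 80 °C, sealed tube; 1 M HCl, 0 °C
Reagents that add atoms: none
Why: Fluoride removes the silyl group of 15 with loss of triflate to give aryne 17, and the carboxylate oxygen of 16 adds to the aryne carbon remote from the flanking benzyloxy group, so that the aryl anion sits beside that inductively withdrawing oxygen. The anion attacks the adjacent acyl carbon through a four-membered alkoxide that opens to the 2-acylphenoxide, a net insertion of the aryne into the C–O bond that forms C4–C4a and O1–C8a of unit 2. The closest known reaction is the CsF-mediated insertion of arynes into the C–O bond of carboxylic acids, α,β-unsaturated ones among them, which gives ortho-hydroxyaryl ketones. No ring is closed and no stereocentre is formed. The step needs regioselective addition to the unsymmetrical aryne, which the C3 benzyloxy group secures, and acyl transfer faster than protonation of the aryl anion, for which the acid is used as its dry cesium salt in THF so that no bifluoride or other proton donor is present. The moderate temperature and the chelated, weakly nucleophilic phenoxide should keep the ynone from closing in the flask, and any closure in this aprotic medium would be expected to be 6-endo and to lead to 20.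

Step 9
Reactants: 18 1-[2,4-bis(benzyloxy)-6-hydroxyphenyl]-3-(3-{2-[4-(benzyloxy)phenyl]-5,7-dimethoxy-4-oxo-4H-chromen-3-yl}-4-methoxyphenyl)prop-2-yn-1-one
Product: 20 3-{5-[5,7-bis(benzyloxy)-4-oxo-4H-chromen-2-yl]-2-methoxyphenyl}-2-[4-(benzyloxy)phenyl]-5,7-dimethoxy-4H-chromen-4-one, via enaminone 19 (not isolated)
Conditions: Et2NH (5 equiv), EtOH–THF, 60 °C
Reagents that add atoms: none
Why: Conjugate addition of diethylamine gives the β-enaminone and the phenol then displaces the amine at the β-carbon by addition–elimination, the established way to obtain the 6-endo flavone and not the 5-exo aurone from a 2-hydroxyaryl ynone.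

Step 10
Reactants: 20 3-{5-[5,7-bis(benzyloxy)-4-oxo-4H-chromen-2-yl]-2-methoxyphenyl}-2-[4-(benzyloxy)phenyl]-5,7-dimethoxy-4H-chromen-4-one
Product: 21 3-[5-(5,7-dihydroxy-4-oxo-4H-chromen-2-yl)-2-methoxyphenyl]-5-hydroxy-2-(4-hydroxyphenyl)-7-methoxy-4H-chromen-4-one (CNP0288914.0)
Conditions: BCl3 (1 M in CH2Cl2, 10 equiv), C6HMe5 (10 equiv), CH2Cl2, −78 → 0 °C; then 1 M HCl
Reagents that add atoms: none
Why: Lewis-acid ether cleavage by BCl3 should remove the aryl benzyl ethers, with the benzyl cation taken up by pentamethylbenzene, and the methyl ether peri to the C4 carbonyl of unit 1 through a six-membered boron chelate, whereas the unchelated methyl ethers at C7 and on the anisole ring are inert to BCl3 at this temperature.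

**Compound list**

1 | 3,5-dimethoxyphenol | COc1cc(O)cc(OC)c1 | starting material
2 | 2-(5-bromo-2-methoxyphenyl)acetic acid | COc1ccc(Br)cc1CC(=O)O | starting material
3 | 2-(5-bromo-2-methoxyphenyl)-1-(2-hydroxy-4,6-dimethoxyphenyl)ethan-1-one | COc1cc(O)c(C(=O)Cc2cc(Br)ccc2OC)c(OC)c1 | intermediate
4 | 4-(benzyloxy)benzoyl chloride | O=C(Cl)c1ccc(OCc2ccccc2)cc1 | starting material
5 | 2-[2-(5-bromo-2-methoxyphenyl)acetyl]-3,5-dimethoxyphenyl 4-(benzyloxy)benzoate | COc1cc(OC(=O)c2ccc(OCc3ccccc3)cc2)c(C(=O)Cc2cc(Br)ccc2OC)c(OC)c1 | intermediate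
6 | 1-[4-(benzyloxy)phenyl]-2-(5-bromo-2-methoxyphenyl)-3-(2-hydroxy-4,6-dimethoxyphenyl)propane-1,3-dione (racemic, enolisable) | COc1cc(O)c(C(=O)C(C(=O)c2ccc(OCc3ccccc3)cc2)c2cc(Br)ccc2OC)c(OC)c1 | intermediate (not isolated)
7 | 2-[4-(benzyloxy)phenyl]-3-(5-bromo-2-methoxyphenyl)-5,7-dimethoxy-4H-chromen-4-one | COc1cc(OC)c2c(=O)c(-c3cc(Br)ccc3OC)c(-c3ccc(OCc4ccccc4)cc3)oc2c1 | intermediate
8 | ethynyltrimethylsilane | C#C[Si](C)(C)C | starting material
9 | 2-[4-(benzyloxy)phenyl]-5,7-dimethoxy-3-{2-methoxy-5-[(trimethylsilyl)ethynyl]phenyl}-4H-chromen-4-one | COc1cc(OC)c2c(=O)c(-c3cc(C#C[Si](C)(C)C)ccc3OC)c(-c3ccc(OCc4ccccc4)cc3)oc2c1 | intermediate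
10 | 3-(3-{2-[4-(benzyloxy)phenyl]-5,7-dimethoxy-4-oxo-4H-chromen-3-yl}-4-methoxyphenyl)prop-2-ynoic acid | COc1cc(OC)c2c(=O)c(-c3cc(C#CC(=O)O)ccc3OC)c(-c3ccc(OCc4ccccc4)cc3)oc2c1 | intermediate
11 | 3,5-bis(benzyloxy)phenol | Oc1cc(OCc2ccccc2)cc(OCc2ccccc2)c1 | starting material
12 | 3,5-bis(benzyloxy)-2-bromophenol | Oc1cc(OCc2ccccc2)cc(OCc2ccccc2)c1Br | intermediate
13 | [3,5-bis(benzyloxy)-2-bromophenoxy]trimethylsilane | C[Si](C)(C)Oc1cc(OCc2ccccc2)cc(OCc2ccccc2)c1Br | intermediate (not isolated)
14 | lithium 3,5-bis(benzyloxy)-2-(trimethylsilyl)phenoxide | [Li+].[O-]c1cc(OCc2ccccc2)cc(OCc2ccccc2)c1[Si](C)(C)C | intermediate (not isolated)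
15 | 3,5-bis(benzyloxy)-2-(trimethylsilyl)phenyl trifluoromethanesulfonate | C[Si](C)(C)c1c(OS(=O)(=O)C(F)(F)F)cc(OCc2ccccc2)cc1OCc1ccccc1 | intermediate
16 | cesium 3-(3-{2-[4-(benzyloxy)phenyl]-5,7-dimethoxy-4-oxo-4H-chromen-3-yl}-4-methoxyphenyl)prop-2-ynoate | COc1cc(OC)c2c(=O)c(-c3cc(C#CC(=O)[O-])ccc3OC)c(-c3ccc(OCc4ccccc4)cc3)oc2c1.[Cs+] | intermediate (not isolated)
17 | 3,5-bis(benzyloxy)benzyne (1,2-didehydro-3,5-bis(benzyloxy)benzene) | C1#CC(OCc2ccccc2)=CC(OCc2ccccc2)=C1 | intermediate (not isolated)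
18 | 1-[2,4-bis(benzyloxy)-6-hydroxyphenyl]-3-(3-{2-[4-(benzyloxy)phenyl]-5,7-dimethoxy-4-oxo-4H-chromen-3-yl}-4-methoxyphenyl)prop-2-yn-1-one | COc1cc(OC)c2c(=O)c(-c3cc(C#CC(=O)c4c(O)cc(OCc5ccccc5)cc4OCc4ccccc4)ccc3OC)c(-c3ccc(OCc4ccccc4)cc3)oc2c1 | intermediate
19 | (E)-1-[2,4-bis(benzyloxy)-6-hydroxyphenyl]-3-(3-{2-[4-(benzyloxy)phenyl]-5,7-dimethoxy-4-oxo-4H-chromen-3-yl}-4-methoxyphenyl)-3-(diethylamino)prop-2-en-1-one | COc1cc(OC)c2c(=O)c(-c3cc(/C(=C\C(=O)c4c(O)cc(OCc5ccccc5)cc4OCc4ccccc4)N(CC)CC)ccc3OC)c(-c3ccc(OCc4ccccc4)cc3)oc2c1 | intermediate (not isolated)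
20 | 3-{5-[5,7-bis(benzyloxy)-4-oxo-4H-chromen-2-yl]-2-methoxyphenyl}-2-[4-(benzyloxy)phenyl]-5,7-dimethoxy-4H-chromen-4-one | COc1cc(OC)c2c(=O)c(-c3cc(-c4cc(=O)c5c(OCc6ccccc6)cc(OCc6ccccc6)cc5o4)ccc3OC)c(-c3ccc(OCc4ccccc4)cc3)oc2c1 | intermediate
21 | 3-[5-(5,7-dihydroxy-4-oxo-4H-chromen-2-yl)-2-methoxyphenyl]-5-hydroxy-2-(4-hydroxyphenyl)-7-methoxy-4H-chromen-4-one | COc1cc(O)c2c(=O)c(-c3cc(-c4cc(=O)c5c(O)cc(O)cc5o4)ccc3OC)c(-c3ccc(O)cc3)oc2c1 | target

**Step count and risks**

Total step count: 10. Longest linear sequence: 8 steps (steps 1–5, then 8–10). The aryne precursor branch (steps 6–7) joins at step 8.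

Steps most likely to fail:

1. Step 8. The aryl anion may be protonated before it reaches the acyl carbon, which stops the sequence at O-arylation. The phenoxide may also close onto the ynone in the flask, or the propiolate may lose CO2 on heating. Fallback: the junction of rings A and C of unit 2 is made by carbonylation, setting out from 9 and 11. K2CO3 in MeOH–THF should remove the silyl group of 9 to give 2-[4-(benzyloxy)phenyl]-3-(5-ethynyl-2-methoxyphenyl)-5,7-dimethoxy-4H-chromen-4-one F1. N-Iodosuccinimide in CH2Cl2 at low temperature should convert 11 into 3,5-bis(benzyloxy)-2-iodophenol F2. A carbonylative Sonogashira coupling of F1 and F2 (PdCl2(PPh3)2, CO at 1 atm, Et2NH, 60–100 °C) should form ynone 18 in the flask, and the diethylamine present carries it through 19 to the flavone, so the route is rejoined at 20.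

2. Step 10. Cleavage of the chelated methyl ether may stay incomplete under conditions mild enough to spare the other two methyl ethers, and benzyl cations may alkylate the electron-rich ring A of unit 2 in spite of the scavenger. Fallback: the two deprotections are separated, setting out from 20. Hydrogenolysis (H2, 10% Pd/C, THF–MeOH, rt) should give 3-[5-(5,7-dihydroxy-4-oxo-4H-chromen-2-yl)-2-methoxyphenyl]-2-(4-hydroxyphenyl)-5,7-dimethoxy-4H-chromen-4-one F3. AlCl3 in MeCN at 50 °C should then remove only the C5 methyl group of unit 1, and the route comes back at 21.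

3. Step 6. Bromination may not be selective for C2, with attack at C4 between the two benzyloxy groups or double bromination. Fallback: the bromine is placed by directed ortho-metalation, setting out from 11. Diethylcarbamoyl chloride and K2CO3 in MeCN should give 3,5-bis(benzyloxy)phenyl diethylcarbamate F4. s-BuLi/TMEDA in THF at −78 °C should lithiate the position between the carbamate and a benzyloxy group, and 1,2-dibromoethane at −78 °C should then give 3,5-bis(benzyloxy)-2-bromophenyl diethylcarbamate F5. KOH in refluxing EtOH cleaves the carbamate, and the route is rejoined at 12.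

Further compounds
F1 | step 8 | 2-[4-(benzyloxy)phenyl]-3-(5-ethynyl-2-methoxyphenyl)-5,7-dimethoxy-4H-chromen-4-one | COc1cc(OC)c2c(=O)c(-c3cc(C#C)ccc3OC)c(-c3ccc(OCc4ccccc4)cc3)oc2c1
F2 | step 8 | 3,5-bis(benzyloxy)-2-iodophenol | Oc1cc(OCc2ccccc2)cc(OCc2ccccc2)c1I
F3 | step 10 | 3-[5-(5,7-dihydroxy-4-oxo-4H-chromen-2-yl)-2-methoxyphenyl]-2-(4-hydroxyphenyl)-5,7-dimethoxy-4H-chromen-4-one | COc1cc(OC)c2c(=O)c(-c3cc(-c4cc(=O)c5c(O)cc(O)cc5o4)ccc3OC)c(-c3ccc(O)cc3)oc2c1
F4 | step 6 | 3,5-bis(benzyloxy)phenyl diethylcarbamate | CCN(CC)C(=O)Oc1cc(OCc2ccccc2)cc(OCc2ccccc2)c1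
F5 | step 6 | 3,5-bis(benzyloxy)-2-bromophenyl diethylcarbamate | CCN(CC)C(=O)Oc1cc(OCc2ccccc2)cc(OCc2ccccc2)c1Br
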